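**Plan**

- Enabling feature: in ring C, C2 is a benzylic carbon bonded to O1 and C3 lies next to the C4 ketone. Opening C2–C3 therefore leaves O1–C2 as the methylene of an aryl benzyl ether and C3 as the carbene carbon of an aryl diazomethyl ketone.
- Cuts, in order: the O-protecting groups; C2–C3 (ring C); C3–C4 (a diazomethane unit onto an aroyl chloride); the ring A–CH2 bond at C6 (C-benzylation of 2,4,6-trihydroxybenzaldehyde).
- Forward: the ring D benzyl bromide 5 is made in three steps and joined to C3 of aldehyde 6. O4 and O6 are benzylated (the O6 benzyl later supplies C2, its hydrogen and ring B) and the hindered O2 is silylated. The formyl group is oxidised and homologated to the diazoketone, ring C is closed, and the silyl and benzyl groups are removed.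
- Regiochemistry (6-benzyl, not 8-benzyl) follows from benzylating the less hindered ortho oxygen, the only one that can then deliver C2.
- Stereochemistry: C2 (S), the only stereocentre, is set by the chiral dirhodium carboxylate in the insertion and is kept by base-free conditions afterwards.

Key step: step 9

Assumption: the enantiomer of Rh2(PTTL)4 that leads to the (2S) product in this benzylic insertion is the one used.
Numbering: flavanone numbering is used (O1, C2, C3, C4; ring A the fused benzene ring, ring B the 2-phenyl group, ring C the pyranone); the catechol ring of the 6-benzyl group is called ring D.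

**Route**

Step 1
Reactants: 1 2,3-dihydroxybenzaldehyde; 2 benzyl bromide
Product: 3 2,3-bis(benzyloxy)benzaldehyde
Conditions: 2 (2.2 equiv in all), K2CO3 (3 equiv), DMF, rt → 60 °C
Reagents that add atoms: benzyl bromide (the second equivalent of 2), BrCc1ccccc1
Why: Double Williamson ether synthesis, in which each of the two catechol phenoxides is alkylated by one molecule of the benzylic bromide while the aldehyde is inert.

Step 2
Reactants: 3 2,3-bis(benzyloxy)benzaldehyde
Product: 4 [2,3-bis(benzyloxy)phenyl]methanol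
Conditions: NaBH4, MeOH/THF, 0 °C
Reagents that add atoms: none
Why: Chemoselective hydride reduction of an aryl aldehyde to the benzylic alcohol, which leaves the benzyl ethers untouched.

Step 3
Reactants: 4 [2,3-bis(benzyloxy)phenyl]methanol
Product: 5 1,2-bis(benzyloxy)-3-(bromomethyl)benzene
Conditions: PBr3, CH2Cl2, 0 °C
Reagents that add atoms: phosphorus tribromide, BrP(Br)Br
Why: Bromination of a benzylic alcohol through its phosphite ester and SN2 displacement by bromide, fast enough at 0 °C to spare the aryl benzyl ethers.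

Step 4
Reactants: 6 2,4,6-trihydroxybenzaldehyde; 5 1,2-bis(benzyloxy)-3-(bromomethyl)benzene
Product: 7 3-[2,3-bis(benzyloxy)benzyl]-2,4,6-trihydroxybenzaldehyde
Conditions: 6 (2 equiv), DBU, THF, 0 °C → rt, slow addition of 5
Reagents that add atoms: none
Why: C-alkylation of an acylphloroglucinol, in which the ambident phenoxide reacts with the soft benzylic bromide at a ring carbon; C3 and C5 of 6 are equivalent, so one mono-alkylation product should arise, and the excess of 6 limits a second alkylation.

Step 5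
Reactants: 7 3-[2,3-bis(benzyloxy)benzyl]-2,4,6-trihydroxybenzaldehyde; 2 benzyl bromide
Product: 8 4,6-bis(benzyloxy)-3-[2,3-bis(benzyloxy)benzyl]-2-hydroxybenzaldehyde
Conditions: 2 (2.1 equiv in all), K2CO3, DMF, 0 °C → rt
Reagents that add atoms: benzyl bromide (the second equivalent of 2), BrCc1ccccc1
Why: Regioselective double Williamson etherification, in which O4 (para to the formyl group, most acidic) and then the open O6 each take one benzyl group, while the O2 hydroxyl, wedged between the formyl group and the new benzyl substituent and hydrogen-bonded to the carbonyl, stays free, as is usual for 3-alkylated acylphloroglucinols.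

Step 6
Reactants: 8 4,6-bis(benzyloxy)-3-[2,3-bis(benzyloxy)benzyl]-2-hydroxybenzaldehyde
Product: 9 4,6-bis(benzyloxy)-3-[2,3-bis(benzyloxy)benzyl]-2-[(tert-butyldimethylsilyl)oxy]benzaldehyde
Conditions: TBSOTf, 2,6-lutidine, CH2Cl2, 0 °C → rt
Reagents that add atoms: tert-butyldimethylsilyl trifluoromethanesulfonate, CC(C)(C)[Si](C)(C)OS(=O)(=O)C(F)(F)F
Why: Silylation of a hindered, hydrogen-bonded phenol with a silyl triflate and a hindered pyridine base, which places on the future O5 a group with no C–H bond within reach of the later carbene.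

Step 7
Reactants: 9 4,6-bis(benzyloxy)-3-[2,3-bis(benzyloxy)benzyl]-2-[(tert-butyldimethylsilyl)oxy]benzaldehyde
Product: 10 4,6-bis(benzyloxy)-3-[2,3-bis(benzyloxy)benzyl]-2-[(tert-butyldimethylsilyl)oxy]benzoic acid
Conditions: NaClO2, NaH2PO4, 2-methyl-2-butene (large excess), t-BuOH/THF/H2O, 0 °C → rt
Reagents that add atoms: sodium chlorite, [Na+].[O-]Cl=O
Why: Pinnick oxidation, in which buffered chlorous acid converts the aldehyde into the acid while the excess alkene traps HOCl and so protects the electron-rich ring A from chlorination.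

Step 8
Reactants: 10 4,6-bis(benzyloxy)-3-[2,3-bis(benzyloxy)benzyl]-2-[(tert-butyldimethylsilyl)oxy]benzoic acid; 11 trimethylsilyldiazomethane
Product: 13 1-{4,6-bis(benzyloxy)-3-[2,3-bis(benzyloxy)benzyl]-2-[(tert-butyldimethylsilyl)oxy]phenyl}-2-diazoethan-1-one, via aroyl chloride 12 (not isolated)
Conditions: 1-chloro-N,N,2-trimethylprop-1-en-1-amine, CH2Cl2, 0 °C → rt; then 11 (2.5 equiv), MeCN/THF, 0 °C → rt; non-acidic work-up
Reagents that add atoms: 1-chloro-N,N,2-trimethylprop-1-en-1-amine, CC(C)=C(Cl)N(C)C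
Why: The chloroenamine supplies the chlorine of aroyl chloride 12 under neutral conditions that spare the silyl ether, and acylation of the diazo carbon of 11 with loss of the silyl group as Me3SiCl gives the diazomethyl ketone (first stage of the Arndt–Eistert sequence).

Step 9
Reactants: 13 1-{4,6-bis(benzyloxy)-3-[2,3-bis(benzyloxy)benzyl]-2-[(tert-butyldimethylsilyl)oxy]phenyl}-2-diazoethan-1-one
Product: 14 (2S)-7-(benzyloxy)-6-[2,3-bis(benzyloxy)benzyl]-5-[(tert-butyldimethylsilyl)oxy]-2-phenylchroman-4-one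
Conditions: Rh2(PTTL)4, dirhodium tetrakis[N-phthaloyl-tert-leucinate] (2 mol %, the enantiomer that gives the (2S)-chromanone), 4 Å MS, CH2Cl2, 0 °C, slow addition of 13
Reagents that add atoms: none
Why: Loss of N2 from 13 on the dimer of divalent rhodium gives an electrophilic keto carbene that inserts, in a concerted three-centre transition state with hydride-transfer character, into one C–H bond of the O1 benzyl methylene, which is activated by the neighbouring oxygen and by its own phenyl ring, and so forms C2–C3. The closest known reaction type is the dirhodium-carboxylate-catalysed enantioselective intramolecular C–H insertion of ortho-alkoxyaryl diazoketones next to the ether oxygen, which gives chroman-4-ones. Ring C closes as a six-membered ring by 1,6-insertion, because a closure one atom shorter would end on O1 and not on a C–H bond. The C2 stereocentre is controlled by the catalyst alone: the N-phthaloyl tert-leucinate ligands form a chiral pocket around the carbene that distinguishes the two enantiotopic benzylic hydrogens, the substrate having no other stereocentre. The step needs insertion to win over oxonium ylide formation at O1 with 1,2-benzyl shift and over any reaction on the O5 side; the doubly activated benzylic C–H bond, slow addition at 0 °C to a carboxylate catalyst of moderate electrophilicity, and the bulky silyl group on O5, which shields that oxygen and offers no C–H bond closer than a seven-membered ring, should secure this, while the benzyl ethers on O7 and on ring D are out of reach.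

Step 10
Reactants: 14 (2S)-7-(benzyloxy)-6-[2,3-bis(benzyloxy)benzyl]-5-[(tert-butyldimethylsilyl)oxy]-2-phenylchroman-4-one
Product: 15 (2S)-7-(benzyloxy)-6-[2,3-bis(benzyloxy)benzyl]-5-hydroxy-2-phenylchroman-4-one
Conditions: KHF2, MeOH/THF, rt
Reagents that add atoms: none
Why: Fluoride-mediated cleavage of a phenolic silyl ether under mildly acidic conditions, which avoids the base that would open ring C by retro-oxa-Michael reaction and racemise C2.

Step 11
Reactants: 15 (2S)-7-(benzyloxy)-6-[2,3-bis(benzyloxy)benzyl]-5-hydroxy-2-phenylchroman-4-one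
Product: 16 (2S)-6-(2,3-dihydroxybenzyl)-5,7-dihydroxy-2-phenylchroman-4-one (CNP0348560.1)
Conditions: H2 (1 atm), 10% Pd/C, EtOAc/MeOH, rt, monitored and stopped at full debenzylation
Reagents that add atoms: none
Why: Catalytic hydrogenolysis of the three primary aryl benzyl ethers under neutral conditions, which should leave the ketone and the more hindered secondary C2–O1 bond intact and does not touch the C2 configuration.

**Compound list**

1 | 2,3-dihydroxybenzaldehyde | O=Cc1cccc(O)c1O | starting material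
2 | benzyl bromide | BrCc1ccccc1 | starting material
3 | 2,3-bis(benzyloxy)benzaldehyde | O=Cc1cccc(OCc2ccccc2)c1OCc1ccccc1 | intermediate
4 | [2,3-bis(benzyloxy)phenyl]methanol | OCc1cccc(OCc2ccccc2)c1OCc1ccccc1 | intermediate
5 | 1,2-bis(benzyloxy)-3-(bromomethyl)benzene | BrCc1cccc(OCc2ccccc2)c1OCc1ccccc1 | intermediate
6 | 2,4,6-trihydroxybenzaldehyde | O=Cc1c(O)cc(O)cc1O | starting material
7 | 3-[2,3-bis(benzyloxy)benzyl]-2,4,6-trihydroxybenzaldehyde | O=Cc1c(O)cc(O)c(Cc2cccc(OCc3ccccc3)c2OCc2ccccc2)c1O | intermediate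
8 | 4,6-bis(benzyloxy)-3-[2,3-bis(benzyloxy)benzyl]-2-hydroxybenzaldehyde | O=Cc1c(OCc2ccccc2)cc(OCc2ccccc2)c(Cc2cccc(OCc3ccccc3)c2OCc2ccccc2)c1O | intermediate
9 | 4,6-bis(benzyloxy)-3-[2,3-bis(benzyloxy)benzyl]-2-[(tert-butyldimethylsilyl)oxy]benzaldehyde | O=Cc1c(OCc2ccccc2)cc(OCc2ccccc2)c(Cc2cccc(OCc3ccccc3)c2OCc2ccccc2)c1O[Si](C)(C)C(C)(C)C | intermediate
10 | 4,6-bis(benzyloxy)-3-[2,3-bis(benzyloxy)benzyl]-2-[(tert-butyldimethylsilyl)oxy]benzoic acid | OC(=O)c1c(OCc2ccccc2)cc(OCc2ccccc2)c(Cc2cccc(OCc3ccccc3)c2OCc2ccccc2)c1O[Si](C)(C)C(C)(C)C | intermediate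
11 | trimethylsilyldiazomethane | C[Si](C)(C)C=[N+]=[N-] | starting material
12 | 4,6-bis(benzyloxy)-3-[2,3-bis(benzyloxy)benzyl]-2-[(tert-butyldimethylsilyl)oxy]benzoyl chloride | ClC(=O)c1c(OCc2ccccc2)cc(OCc2ccccc2)c(Cc2cccc(OCc3ccccc3)c2OCc2ccccc2)c1O[Si](C)(C)C(C)(C)C | intermediate
13 | 1-{4,6-bis(benzyloxy)-3-[2,3-bis(benzyloxy)benzyl]-2-[(tert-butyldimethylsilyl)oxy]phenyl}-2-diazoethan-1-one | [N-]=[N+]=CC(=O)c1c(OCc2ccccc2)cc(OCc2ccccc2)c(Cc2cccc(OCc3ccccc3)c2OCc2ccccc2)c1O[Si](C)(C)C(C)(C)C | intermediate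
14 | (2S)-7-(benzyloxy)-6-[2,3-bis(benzyloxy)benzyl]-5-[(tert-butyldimethylsilyl)oxy]-2-phenylchroman-4-one | O=C1C[C@@H](c2ccccc2)Oc2cc(OCc3ccccc3)c(Cc3cccc(OCc4ccccc4)c3OCc3ccccc3)c(O[Si](C)(C)C(C)(C)C)c21 | intermediate
15 | (2S)-7-(benzyloxy)-6-[2,3-bis(benzyloxy)benzyl]-5-hydroxy-2-phenylchroman-4-one | O=C1C[C@@H](c2ccccc2)Oc2cc(OCc3ccccc3)c(Cc3cccc(OCc4ccccc4)c3OCc3ccccc3)c(O)c21 | intermediate
16 | (2S)-6-(2,3-dihydroxybenzyl)-5,7-dihydroxy-2-phenylchroman-4-one | O=C1C[C@@H](c2ccccc2)Oc2cc(O)c(Cc3cccc(O)c3O)c(O)c21 | target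

**Step count and risks**

Total step count: 11. Longest linear sequence: 11 steps (steps 1 to 11 from 2,3-dihydroxybenzaldehyde; 8 steps from 2,4,6-trihydroxybenzaldehyde).

Steps most likely to fail:

1. Step 9. The carbene may be captured by the lone pair of O1 (oxonium ylide, then 1,2-benzyl shift to a benzofuranone) instead of inserting, or the two enantiotopic hydrogens may be poorly distinguished. The fallback sets out from 9 and comes back at 14; it forms O1–C2 first and introduces the phenyl group last, without a carbene.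
   - The benzyl ether ortho to the formyl group of 9 is cleaved selectively by chelation with MgBr2·OEt2 (toluene/Et2O, warm), the silyl ether oxygen being a poor donor and the other benzyl ethers having no carbonyl neighbour. This should give 4-(benzyloxy)-3-[2,3-bis(benzyloxy)benzyl]-2-[(tert-butyldimethylsilyl)oxy]-6-hydroxybenzaldehyde F1.
   - Excess ethynylmagnesium bromide (THF, 0 °C) adds to give rac-1-{4-(benzyloxy)-3-[2,3-bis(benzyloxy)benzyl]-2-[(tert-butyldimethylsilyl)oxy]-6-hydroxyphenyl}prop-2-yn-1-ol F2.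
   - MnO2 (CH2Cl2) oxidises it to 1-{4-(benzyloxy)-3-[2,3-bis(benzyloxy)benzyl]-2-[(tert-butyldimethylsilyl)oxy]-6-hydroxyphenyl}prop-2-yn-1-one F3.
   - Amine-mediated conjugate addition of the phenol (Et2NH, EtOH, rt) closes ring C to 7-(benzyloxy)-6-[2,3-bis(benzyloxy)benzyl]-5-[(tert-butyldimethylsilyl)oxy]-4H-chromen-4-one F4.
   - Asymmetric conjugate addition of phenylboronic acid with Pd(OCOCF3)2 and the tert-butyl pyridine-oxazoline ligand of the hand that delivers the (2S) product (NH4PF6, H2O, 1,2-dichloroethane, 60 °C) then gives 14.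

2. Step 4. The phloroglucinolate may be alkylated on oxygen instead of carbon, or a second C-alkylation may follow. The fallback sets out from 6 (using 2 and 5) and comes back at 8; it replaces the ambident-anion alkylation by a cross-coupling and also fixes the position of the free hydroxyl without relying on the regioselectivity of step 5.
   - 6 is first benzylated on O4 and O6 (two equivalents of 2, K2CO3, DMF) to 4,6-bis(benzyloxy)-2-hydroxybenzaldehyde F5.
   - Iodination ortho to the free hydroxyl (N-iodosuccinimide, DMF, 0 °C) gives 4,6-bis(benzyloxy)-2-hydroxy-3-iodobenzaldehyde F6.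
   - Bromide 5 is converted with zinc dust and LiCl in THF into [2,3-bis(benzyloxy)benzyl]zinc bromide F7.
   - Negishi coupling of F6 with an excess of F7 (Pd(OAc)2, SPhos, THF, slow addition to tolerate the free phenol) gives 8.

3. Step 8. Acylation of the silyldiazomethane by the doubly ortho-substituted, electron-rich aroyl chloride may be slow, with competing loss of the silyl ether or acid-induced closure to a benzofuranone through traces of HCl. The fallback sets out from 9 and comes back at 13; the diazo group comes from a sulfonyl azide onto a methyl ketone, and no acid chloride is needed.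
   - MeMgBr (THF, −78 °C) adds to 9 to give rac-1-{4,6-bis(benzyloxy)-3-[2,3-bis(benzyloxy)benzyl]-2-[(tert-butyldimethylsilyl)oxy]phenyl}ethan-1-ol F8.
   - Dess–Martin periodinane (CH2Cl2, NaHCO3, rt) oxidises it to 1-{4,6-bis(benzyloxy)-3-[2,3-bis(benzyloxy)benzyl]-2-[(tert-butyldimethylsilyl)oxy]phenyl}ethan-1-one F9.
   - Enolisation with LiN(SiMe3)2 at −78 °C and immediate trapping with 2,2,2-trifluoroethyl trifluoroacetate gives 1-{4,6-bis(benzyloxy)-3-[2,3-bis(benzyloxy)benzyl]-2-[(tert-butyldimethylsilyl)oxy]phenyl}-4,4,4-trifluorobutane-1,3-dione F10.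
   - F10 is treated without purification with methanesulfonyl azide, Et3N and water in MeCN (detrifluoroacetylative diazo transfer) to give 13.

Further compounds
F1 | step 9 | 4-(benzyloxy)-3-[2,3-bis(benzyloxy)benzyl]-2-[(tert-butyldimethylsilyl)oxy]-6-hydroxybenzaldehyde | O=Cc1c(O)cc(OCc2ccccc2)c(Cc2cccc(OCc3ccccc3)c2OCc2ccccc2)c1O[Si](C)(C)C(C)(C)C
F2 | step 9 | rac-1-{4-(benzyloxy)-3-[2,3-bis(benzyloxy)benzyl]-2-[(tert-butyldimethylsilyl)oxy]-6-hydroxyphenyl}prop-2-yn-1-ol | C#CC(O)c1c(O)cc(OCc2ccccc2)c(Cc2cccc(OCc3ccccc3)c2OCc2ccccc2)c1O[Si](C)(C)C(C)(C)C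
F3 | step 9 | 1-{4-(benzyloxy)-3-[2,3-bis(benzyloxy)benzyl]-2-[(tert-butyldimethylsilyl)oxy]-6-hydroxyphenyl}prop-2-yn-1-one | C#CC(=O)c1c(O)cc(OCc2ccccc2)c(Cc2cccc(OCc3ccccc3)c2OCc2ccccc2)c1O[Si](C)(C)C(C)(C)C
F4 | step 9 | 7-(benzyloxy)-6-[2,3-bis(benzyloxy)benzyl]-5-[(tert-butyldimethylsilyl)oxy]-4H-chromen-4-one | O=c1ccoc2cc(OCc3ccccc3)c(Cc3cccc(OCc4ccccc4)c3OCc3ccccc3)c(O[Si](C)(C)C(C)(C)C)c12
F5 | step 4 | 4,6-bis(benzyloxy)-2-hydroxybenzaldehyde | O=Cc1c(O)cc(OCc2ccccc2)cc1OCc1ccccc1
F6 | step 4 | 4,6-bis(benzyloxy)-2-hydroxy-3-iodobenzaldehyde | O=Cc1c(O)c(I)c(OCc2ccccc2)cc1OCc1ccccc1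
F7 | step 4 | [2,3-bis(benzyloxy)benzyl]zinc bromide | Br[Zn]Cc1cccc(OCc2ccccc2)c1OCc1ccccc1
F8 | step 8 | rac-1-{4,6-bis(benzyloxy)-3-[2,3-bis(benzyloxy)benzyl]-2-[(tert-butyldimethylsilyl)oxy]phenyl}ethan-1-ol | CC(O)c1c(OCc2ccccc2)cc(OCc2ccccc2)c(Cc2cccc(OCc3ccccc3)c2OCc2ccccc2)c1O[Si](C)(C)C(C)(C)C
F9 | step 8 | 1-{4,6-bis(benzyloxy)-3-[2,3-bis(benzyloxy)benzyl]-2-[(tert-butyldimethylsilyl)oxy]phenyl}ethan-1-one | CC(=O)c1c(OCc2ccccc2)cc(OCc2ccccc2)c(Cc2cccc(OCc3ccccc3)c2OCc2ccccc2)c1O[Si](C)(C)C(C)(C)C
F10 | step 8 | 1-{4,6-bis(benzyloxy)-3-[2,3-bis(benzyloxy)benzyl]-2-[(tert-butyldimethylsilyl)oxy]phenyl}-4,4,4-trifluorobutane-1,3-dione | O=C(CC(=O)C(F)(F)F)c1c(OCc2ccccc2)cc(OCc2ccccc2)c(Cc2cccc(OCc3ccccc3)c2OCc2ccccc2)c1O[Si](C)(C)C(C)(C)C
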